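**Retrosynthetic overview**
1. Target 24 ⇐ acrylate 22 (Morita–Baylis–Hillman hydroxymethylation) ⇐ enal 21 (1,2-reduction of the C15 aldehyde).
2. Key step: the ten-membered ring of 21 ⇐ trans-decalin mesylate aldehyde 19 by ring expansion, an amine-catalysed vinylogous Grob fragmentation of the C5–C10 ring-fusion bond that sets both ring olefins.
3. 19 ⇐ ketone 15: C8 ketone → 8β-alcohol → Mitsunobu inversion to the 8α-acrylate; C15 silyl ether → aldehyde.
4. 15 ⇐ 12 by double ozonolysis and aldol–lactonisation; 12 ⇐ three-component coupling of enone 4, vinylmagnesium bromide 8 and allylic bromide 7.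
5. Ring order: ring A (Michael/aldol annulation) → ring B and the γ-lactone in one operation → ten-membered ring by cleaving the bond shared by rings A and B.

Assumption: the silyl group of commercial aldehyde 1 is a protecting group and is not counted in its heavy-atom total (C3O2 skeleton, five atoms).

Convention: germacrane/eudesmane numbering throughout (ring carbons C1–C10, lactone C11–C13, C14 = methyl on C10, C15 on C4); in the decalins β is the face of the C10 methyl. Compounds 7 and 10–14 are about 1:1 mixtures at the ester α-carbon (future C11), which converges in step 6.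

**Step 1**
Reactants: 1 3-[(tert-butyldimethylsilyl)oxy]propanal; 2 pent-1-en-3-one
Product: 4 (R)-4-{[(tert-butyldimethylsilyl)oxy]methyl}-2-methylcyclohex-2-en-1-one, via Michael adduct 3 (not isolated)
Conditions: (S)-2-[methoxy(diphenyl)methyl]pyrrolidine (5 mol %), ethyl 3,4-dihydroxybenzoate (20 mol %), neat, 4 °C; then Bn2NH·TFA (20 mol %), toluene, rt
Reagents that add atoms: none
Why: Enamine-mediated asymmetric Michael addition to the vinyl ketone (the catalyst shields one enamine face and sets C4, about 95% ee) followed by intramolecular aldol condensation (Robinson-type annulation), which can only close from the ethyl ketone α-carbon onto the aldehyde.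

**Step 2**
Reactants: 5 methyl propanoate; 6 3-bromo-2-(bromomethyl)prop-1-ene
Product: 7 methyl 4-(bromomethyl)-2-methylpent-4-enoate (racemic)
Conditions: LiN(i-Pr)2, THF, −78 °C; then 6 (3 equiv), −78 → −20 °C
Reagents that add atoms: none
Why: Ester enolate alkylation with an excess of the symmetrical allylic dibromide stops at monoalkylation (SN2 and SN2' give the same product); the new centre is left racemic because it is equilibrated in step 6.

**Step 3**
Reactants: 4 (R)-enone; 8 vinylmagnesium bromide; 7 allylic bromide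
Product: 10 methyl 4-{[(1R,2S,3R)-3-{[(tert-butyldimethylsilyl)oxy]methyl}-1-methyl-6-oxo-2-vinylcyclohexyl]methyl}-2-methylpent-4-enoate, via bromomagnesium enolate 9 (not isolated)
Conditions: CH2=CHMgBr, CuBr·SMe2 (10 mol %), THF, −78 °C; then 7, DMPU, −78 → 0 °C
Reagents that add atoms: none
Why: Copper-catalysed conjugate addition of the vinyl group anti to the C4 substituent, then C-alkylation of enolate 9 by the allylic bromide anti to the new vinyl group (three-component conjugate addition–alkylation); this puts the two future ring B arms trans on ring A and creates the C10 quaternary centre (expected dr about 6:1, minor epimer removed by chromatography).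

**Step 4**
Reactants: 10 ketone
Product: 11 methyl 4-{[(1R,2S,3R,6R)-3-{[(tert-butyldimethylsilyl)oxy]methyl}-6-hydroxy-1-methyl-2-vinylcyclohexyl]methyl}-2-methylpent-4-enoate
Conditions: NaBH4, MeOH/THF, −20 °C
Reagents that add atoms: none
Why: Borohydride reduction by axial attack on the face opposite the axial C10 methyl gives the equatorial alcohol cis to that methyl (future 1β-oxygen); the ester is untouched at this temperature.

**Step 5**
Reactants: 11 alcohol
Product: 12 the C1 methanesulfonate of 11
Conditions: MsCl, Et3N, CH2Cl2, 0 °C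
Reagents that add atoms: methanesulfonyl chloride, CS(=O)(=O)Cl
Why: Sulfonylation with retention; the equatorial neopentyl-type mesylate has no antiperiplanar hydrogen and no accessible backside, so it survives the later basic, reductive and Mitsunobu steps until the fragmentation.

**Step 6**
Reactants: 12 mesylate
Product: 15 1β-(methanesulfonyloxy)-15-[(tert-butyldimethylsilyl)oxy]-8-oxo-4βH,5αH,7αH,11βH-eudesman-6α,12-olide, via keto-aldehyde 13 (not isolated), via aldol hydroxy ester 14 (not isolated)
Conditions: O3, CH2Cl2, −78 °C; Me2S, rt; solvent exchange; then KOt-Bu (0.3 equiv), THF/t-BuOH, 0 °C → rt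
Reagents that add atoms: ozone, [O-][O+]=O
Why: Ozonolysis turns the vinyl group into the C6 aldehyde and the 1,1-disubstituted alkene into the C8 ketone; reversible base-catalysed intramolecular aldol addition (C7 enolate onto C6, chair transition state avoiding a 1,3-diaxial clash with the C10 methyl) then gives the all-equatorial trans-decalin, the 6α-hydroxyl lactonises onto the ester, and the epimerisable C7 and C11 centres settle as the trans-fused lactone with the 11-methyl anti to C8 (11S).

**Step 7**
Reactants: 15 ketone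
Product: 16 the 8β-hydroxy analogue of 15 (8-oxo → 8β-OH, axial)
Conditions: LiBH(s-Bu)3, THF, −78 °C
Reagents that add atoms: none
Why: The bulky trialkylborohydride attacks C8 from the equatorial α side because the axial β approach is blocked by the syn-axial C10 methyl, giving the axial 8β-alcohol; the γ-lactone and mesylate are not reduced at −78 °C.

**Step 8**
Reactants: 16 8β-alcohol; 17 acrylic acid
Product: 18 1β-(methanesulfonyloxy)-8α-(acryloyloxy)-15-[(tert-butyldimethylsilyl)oxy]-4βH,5αH,7αH,11βH-eudesman-6α,12-olide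
Conditions: PPh3, DIAD, toluene, 0 °C → rt
Reagents that add atoms: none
Why: Mitsunobu esterification, SN2 displacement of the oxyphosphonium ion by acrylate with inversion, converts the axial 8β-alcohol into the equatorial 8α-ester (8S) required by the target.

**Step 9**
Reactants: 18 silyl ether
Product: 19 1β-(methanesulfonyloxy)-8α-(acryloyloxy)-15-oxo-4βH,5αH,7αH,11βH-eudesman-6α,12-olide
Conditions: PhI(OAc)2, TEMPO (20 mol %), Bi(OTf)3 (5 mol %), wet MeCN/THF, rt
Reagents that add atoms: none
Why: One-pot oxidative deprotection, Lewis-acid-catalysed cleavage of the primary silyl ether followed by oxoammonium oxidation of the liberated alcohol, gives the C15 aldehyde without touching acrylate, lactone or mesylate.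

**Step 10**
Reactants: 19 mesylate aldehyde
Product: 21 (1(10)E,4Z)-8α-(acryloyloxy)-15-oxo-11βH-germacra-1(10),4-dien-6α,12-olide, via enamine 20 (not isolated)
Conditions: H2NC(CH3)2CH2NHC(S)NHAr (Ar = 3,5-(CF3)2C6H3, 20 mol %), PhCO2H (20 mol %), i-Pr2NEt (1.5 equiv), toluene, 50 °C
Reagents that add atoms: none
Why: Proposed new method: the hindered primary amine of a bifunctional amine–thiourea catalyst condenses with the α-branched aldehyde to enamine 20, whose nitrogen lone pair pushes through C15=C4 into the C5–C10 σ-bond (antiperiplanar to the equatorial C1–OMs bond, which the thiourea activates by hydrogen bonding), so that C4=C5 and C1=C10 form as the ring-fusion bond breaks and mesylate leaves, giving the E,E-cyclodecadiene stereospecifically from the trans-decalin, and hydrolysis of the conjugated iminium releases 21 and the catalyst; the tert-alkyl amine is too hindered for aza-Michael addition to the acrylate, and the closest known reaction types are the alkoxide-induced enolate-assisted 1,4-fragmentation of mesyloxy-decalin carbaldehydes and the Grob fragmentation of γ-amino sulfonates.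

**Step 11**
Reactants: 21 enal
Product: 22 (1(10)E,4Z)-8α-(acryloyloxy)-15-hydroxy-11βH-germacra-1(10),4-dien-6α,12-olide
Conditions: NaBH4, CeCl3·7H2O, MeOH, −78 °C
Reagents that add atoms: none
Why: Luche reduction gives selective 1,2-reduction of the conjugated aldehyde; acrylate, lactone and ring olefins are untouched at −78 °C.

**Step 12**
Reactants: 22 acrylate; 23 formaldehyde
Product: 24 target, 11β,13-dihydroonopordopicrin
Conditions: aq. CH2O, DABCO (1 equiv), 1,4-dioxane/H2O, rt
Reagents that add atoms: none
Why: Morita–Baylis–Hillman reaction: DABCO adds reversibly to the acrylate and the ammonium enolate is trapped by formaldehyde, installing the α-hydroxymethyl group without affecting any stereocentre.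

**Compound list**
1 | 3-[(tert-butyldimethylsilyl)oxy]propanal | O=CCCO[Si](C)(C)C(C)(C)C | starting material
2 | pent-1-en-3-one (ethyl vinyl ketone) | CCC(=O)C=C | starting material
3 | (S)-2-{[(tert-butyldimethylsilyl)oxy]methyl}-5-oxoheptanal (Michael adduct) | CCC(=O)CC[C@@H](CO[Si](C)(C)C(C)(C)C)C=O | intermediate (not isolated)
4 | (R)-4-{[(tert-butyldimethylsilyl)oxy]methyl}-2-methylcyclohex-2-en-1-one | CC1=C[C@H](CO[Si](C)(C)C(C)(C)C)CCC1=O | intermediate
5 | methyl propanoate | CCC(=O)OC | starting material
6 | 3-bromo-2-(bromomethyl)prop-1-ene | C=C(CBr)CBr | starting material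
7 | methyl 4-(bromomethyl)-2-methylpent-4-enoate (racemic) | COC(=O)C(C)CC(=C)CBr | intermediate
8 | vinylmagnesium bromide | C=C[Mg]Br | starting material
9 | bromomagnesium enolate of (3S,4R)-4-{[(tert-butyldimethylsilyl)oxy]methyl}-2-methyl-3-vinylcyclohexanone (vinyl trans to CH2OTBS) | C=C[C@H]1[C@H](CO[Si](C)(C)C(C)(C)C)CCC(O[Mg]Br)=C1C | intermediate (not isolated)
10 | methyl 4-{[(1R,2S,3R)-3-{[(tert-butyldimethylsilyl)oxy]methyl}-1-methyl-6-oxo-2-vinylcyclohexyl]methyl}-2-methylpent-4-enoate (vinyl trans to both the side chain and CH2OTBS; 1:1 at the ester α-carbon) | O=C1CC[C@@H](CO[Si](C)(C)C(C)(C)C)[C@H](C=C)[C@@]1(C)CC(=C)CC(C)C(=O)OC | intermediate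
11 | (1R,2S,3R,6R)-6-hydroxy analogue of 10 (OH cis to the ring methyl) | O[C@@H]1CC[C@@H](CO[Si](C)(C)C(C)(C)C)[C@H](C=C)[C@@]1(C)CC(=C)CC(C)C(=O)OC | intermediate
12 | methanesulfonate of 11 | CS(=O)(=O)O[C@@H]1CC[C@@H](CO[Si](C)(C)C(C)(C)C)[C@H](C=C)[C@@]1(C)CC(=C)CC(C)C(=O)OC | intermediate
13 | keto-aldehyde from double ozonolysis of 12 (C6 formyl, C8 ketone; ring configuration unchanged) | CS(=O)(=O)O[C@@H]1CC[C@@H](CO[Si](C)(C)C(C)(C)C)[C@H](C=O)[C@@]1(C)CC(=O)CC(C)C(=O)OC | intermediate (not isolated)
14 | aldol hydroxy ester: trans-decalin with 6α-OH, 7β-CH(CH3)CO2Me, 8-oxo, 1β-OMs, 4α-CH2OTBS | CS(=O)(=O)O[C@@H]1CC[C@@H](CO[Si](C)(C)C(C)(C)C)[C@@H]2[C@@H](O)[C@H](C(C)C(=O)OC)C(=O)C[C@@]12C | intermediate (not isolated)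
15 | 1β-(methanesulfonyloxy)-15-[(tert-butyldimethylsilyl)oxy]-8-oxo-4βH,5αH,7αH,11βH-eudesman-6α,12-olide | CS(=O)(=O)O[C@@H]1CC[C@@H](CO[Si](C)(C)C(C)(C)C)[C@@H]2[C@H]3OC(=O)[C@@H](C)[C@@H]3C(=O)C[C@@]12C | intermediate
16 | 8β-hydroxy analogue of 15 | CS(=O)(=O)O[C@@H]1CC[C@@H](CO[Si](C)(C)C(C)(C)C)[C@@H]2[C@H]3OC(=O)[C@@H](C)[C@@H]3[C@H](O)C[C@@]12C | intermediate
17 | acrylic acid | C=CC(=O)O | starting material
18 | 1β-(methanesulfonyloxy)-8α-(acryloyloxy)-15-[(tert-butyldimethylsilyl)oxy]-4βH,5αH,7αH,11βH-eudesman-6α,12-olide | CS(=O)(=O)O[C@@H]1CC[C@@H](CO[Si](C)(C)C(C)(C)C)[C@@H]2[C@H]3OC(=O)[C@@H](C)[C@@H]3[C@@H](OC(=O)C=C)C[C@@]12C | intermediate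
19 | 1β-(methanesulfonyloxy)-8α-(acryloyloxy)-15-oxo-4βH,5αH,7αH,11βH-eudesman-6α,12-olide | CS(=O)(=O)O[C@@H]1CC[C@@H](C=O)[C@@H]2[C@H]3OC(=O)[C@@H](C)[C@@H]3[C@@H](OC(=O)C=C)C[C@@]12C | intermediate
20 | C15 enamine of 19 with the amine–thiourea catalyst | CS(=O)(=O)O[C@@H]1CCC(=CNC(C)(C)CNC(=S)Nc4cc(C(F)(F)F)cc(C(F)(F)F)c4)[C@@H]2[C@H]3OC(=O)[C@@H](C)[C@@H]3[C@@H](OC(=O)C=C)C[C@@]12C | intermediate (not isolated)
21 | (1(10)E,4Z)-8α-(acryloyloxy)-15-oxo-11βH-germacra-1(10),4-dien-6α,12-olide | C=CC(=O)O[C@H]1C/C(C)=C/CC/C(C=O)=C/[C@H]2OC(=O)[C@@H](C)[C@H]12 | intermediate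
22 | (1(10)E,4Z)-8α-(acryloyloxy)-15-hydroxy-11βH-germacra-1(10),4-dien-6α,12-olide | C=CC(=O)O[C@H]1C/C(C)=C/CC/C(CO)=C/[C@H]2OC(=O)[C@@H](C)[C@H]12 | intermediate
23 | formaldehyde | C=O | starting material
24 | (6R,7R,8S,11S,1(10)E,4Z)-15-hydroxy-8-{[2-(hydroxymethyl)acryloyl]oxy}germacra-1(10),4-dien-6,12-olide (11β,13-dihydroonopordopicrin) | C=C(CO)C(=O)O[C@H]1C/C(C)=C/CC/C(CO)=C/[C@H]2OC(=O)[C@@H](C)[C@H]12 | target

**Step count and risks**
Total step count: 12. Longest linear sequence: 11 steps (1 → 24 through steps 1 and 3–12; step 2 is a one-step side branch).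

Most likely to fail, first: step 10, the new amine-catalysed ring expansion. Enamine formation at the hindered C4 aldehyde may be slow, or the neutral enamine may push too weakly to expel the mesylate. The fallback uses the known enolate-assisted 1,4-fragmentation in stoichiometric form; it sets out from 19 and returns at 21. Compound 19 is converted with TBSOTf/Et3N (CH2Cl2, −78 → 0 °C) into its C15 tert-butyldimethylsilyl enol ether F1. F1 is then treated with anhydrous tetrabutylammonium difluorotriphenylsilicate in THF at 0 °C; the liberated aldehyde enolate fragments across C5–C10 with loss of mesylate to give 21.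

Second: step 8, the Mitsunobu inversion at the hindered axial C8 alcohol, where anti elimination to an alkene can compete. The fallback sets out from ketone 15 and returns at 18. Ketone 15 is reduced under equilibrating Meerwein–Ponndorf–Verley conditions (Al(Oi-Pr)3, i-PrOH, toluene, 80 °C) to the thermodynamically favoured equatorial 8α-alcohol F2. F2 is then acylated with retention by acryloyl chloride (Et3N, DMAP, CH2Cl2, −20 °C) to give 18.

Third: step 3, the one-pot conjugate addition and quaternary alkylation. The magnesium enolate may alkylate sluggishly, and the C4 substituent sits on the face the electrophile must use, so the C10 selectivity may erode. The fallback sets out from 4 and returns at 10. The conjugate addition is run with Me3SiCl present and the regiodefined trimethylsilyl enol ether F3 is isolated. F3 is then cleaved with MeLi (THF, 0 °C) to the lithium enolate, which is alkylated with 7 in THF/DMPU at −78 → −20 °C to give 10; C10 epimers are separated at this stage.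

**Further compounds**
F1 | step 10 | C15 tert-butyldimethylsilyl enol ether of 19 | CS(=O)(=O)O[C@@H]1CCC(=CO[Si](C)(C)C(C)(C)C)[C@@H]2[C@H]3OC(=O)[C@@H](C)[C@@H]3[C@@H](OC(=O)C=C)C[C@@]12C
F2 | step 8 | 8α-hydroxy epimer of 16 (equatorial alcohol) | CS(=O)(=O)O[C@@H]1CC[C@@H](CO[Si](C)(C)C(C)(C)C)[C@@H]2[C@H]3OC(=O)[C@@H](C)[C@@H]3[C@@H](O)C[C@@]12C
F3 | step 3 | trimethylsilyl enol ether corresponding to enolate 9 | C=C[C@H]1[C@H](CO[Si](C)(C)C(C)(C)C)CCC(O[Si](C)(C)C)=C1C
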